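- 6 questions stand on these flasks, and by hand you can bring them down to one number.

| setting | birch | cedar | alder |
|---|---|---|---|
| substrate | 0.30 M | 0.30 M | 0.30 M |
| reagent | 1.50 equiv | 1.50 equiv | 1.50 equiv |
| temperature | 50 °C | 65 °C | 80 °C |
| time | 15 min | 15 min | 15 min |

- which of these there is most of at the end, counted by the substrate in it, birch (substrate / target / over-reaction product)
- which of these there is most of at the end, counted by the substrate in it, cedar (substrate / target / over-reaction product)
- which of these there is most of at the end, counted by the substrate in it, alder (substrate / target / over-reaction product)
- final amount of the leader among these, as a percentage of the substrate charged, in birch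
- final amount of the leader among these, as a percentage of the substrate charged, in cedar
- final amount of the leader among these, as a percentage of the substrate charged, in alder

- amounts and yields of target count crystals too
- given per volume of solution although it is solid: crystals
- the list of constants is for 50 °C, to be carried to other temperatures by the activation energies and enthalpies

    substrate + reagent ⇌ target (K1 = 0.68 M⁻¹, k1 = 0.0080 M⁻¹ s⁻¹, Ea1 = 63.0 kJ mol⁻¹, ΔH1 = −6.00 kJ mol⁻¹)
    target → over-reaction product (k2 = 0.0012 s⁻¹, Ea2 = 97.0 kJ mol⁻¹)
    crystals ⇌ target, rate k3*(cs3 - [target]) while solid is left; crystals form when [target] > cs3 (cs3 = 4.1 mM, k3 = 0.18 s⁻¹)
    (constants at 50 °C)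

- Crystals take up excess target with a half-life of 3.85 s, far shorter than the 9.6 min of dissolved target by step 2, so I hold dissolved target at 4.1 mM while crystals last. Crystals are then target's resting state.
- Step 1 stops when 0.68 times substrate times reagent equals that solubility. In fractions of the substrate charge, with f substrate left and f + 0.500 reagent left, this reads f(f + 0.500) = s, where s is the solubility over K1 times the charge squared, 0.0670 for birch, or −1.17 in powers of ten.
- Solving gives 11.0%, the floor, which is the fraction of substrate left when step 1 stands still against a saturated solution.
- Time: the gap to the floor closes by 0.675 powers of ten in birch and 1.91 in cedar. I therefore integrate birch, which gives 20.5% substrate left, and I put cedar and alder at their floors.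
- Temperature: from birch to alder, step 2 gains 1.33 powers of ten and step 1 gains 0.865. The floor barely moves, to 11.9% in cedar and 12.9% in alder.
- I reckon the loss to over-reaction product as if dissolved target stood at the solubility for the whole time, so at k2 times the solubility, and this estimate gives 1.48% of the charge in birch, 7.32% in cedar and 31.7% in alder.
- Subtracting leaves me with target at 78.0% in birch, 80.7% in cedar and 55.4% in alder.
- Charge: s goes with the inverse square of the substrate concentration, so at fixed equivalents a tenfold cut adds 2 powers of ten to s.
- The forecast names target, target and target as leaders for birch, cedar and alder, at 77%, 79% and 53%, holding that crystallisation “shields most of the target from over-reaction”. My figures stand above these.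
- The flasks give target at 76.5% in birch, target at 77.6% in cedar and target at 49.8% in alder, with over-reaction product at 1.97%, 9.84% and 38.6%. In each flask that is more than my estimated loss . Birch's substrate stands at 21.6%, above its floor of 11.0%, and at 150 min it reads 10.9%.
- Take the floor to a neighbour of birch charged with 0.075 M of substrate, a quarter of birch's charge. Its s rises by 1.20 powers of ten to 1.07, so its floor is 81.5%, far above birch's. At 15.0 min that neighbour holds 86.2% substrate, 5.60% over-reaction product and 8.23% target, of which 2.77% is crystals.

(Its constants were chosen freely; the flask was simulated.)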